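**Plan**

- Retrosynthesis: the pyran ring is opened by cutting O1–C8a and C2–C3 together (the reverse of an aryl 1,2-shift from carbon to oxygen followed by a Prins closure). This leads to a tertiary benzylic hydroperoxide in which C2 is still bonded to C8a. Then C2–CH3 (organocerium addition), C4a–vinyl (Stille coupling) and C8a–C2 (Friedel–Crafts acylation) are cut.
- Enabling feature: O1 sits on C8a, para to the C6 oxygen, so C8a belongs to a para-oxygenated aryl ring that migrates readily from C2 to an electron-poor oxygen. C4 is benzylic and ortho to O1, so attack of C3 on C2 ends in a stabilised cation that loses a proton to give C3=C4.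
- Forward: natural phytol is degraded to the methyl ketone and then to the C17 acid, which acylates 2,5-dimethylresorcinol. Silylation, triflation, vinylation, methyl addition and perhydrolysis follow. The cascade then closes the pyran ring, the only ring formed, and desilylation gives the target.
- Stereochemistry: C4′ and C8′ come unchanged from natural (7R,11R)-phytol. C2 (S) is set in the key step by a chiral confined counteranion. The configuration of the carbinol and hydroperoxide carbon does not matter, because that carbon becomes planar.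

Key step: step 9

Assumption: commercial natural phytol is the (2E,7R,11R) isomer. The antipode of the chiral acid that gives 2S is identified on a model hydroperoxide before use.

**Route**

Step 1
Reactants: 1 natural phytol, (2E,7R,11R)-3,7,11,15-tetramethylhexadec-2-en-1-ol
Product: 3 (6R,10R)-6,10,14-trimethylpentadecan-2-one (phytone), via secondary ozonide 2 (not isolated)
Conditions: O3, CH2Cl2, −78 °C; then Me2S, −78 °C to rt
Reagents that add atoms: ozone, [O-][O+]=O
Why: Ozonolysis cleaves the only C=C bond, the trisubstituted carbon becomes the methyl ketone, and the two remote stereocentres are not touched.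

Step 2
Reactants: 3 (6R,10R)-6,10,14-trimethylpentadecan-2-one
Product: 5 (5R,9R)-5,9,13-trimethyltetradecanoic acid, via tribromomethyl ketone 4 (not isolated)
Conditions: Br2, NaOH, 1,4-dioxane/H2O, 0 °C to rt; then HCl (aq.)
Reagents that add atoms: sodium hydroxide, [Na+].[OH-]
Why: Haloform reaction: the methyl group is brominated three times under base and hydroxide then cleaves the C–CBr3 bond, with no stereocentre near the reacting carbon.

Step 3
Reactants: 5 (5R,9R)-5,9,13-trimethyltetradecanoic acid; 6 2,5-dimethylresorcinol (2,5-dimethylbenzene-1,3-diol)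
Product: 7 (5R,9R)-1-(2,4-dihydroxy-3,6-dimethylphenyl)-5,9,13-trimethyltetradecan-1-one
Conditions: BF3·OEt2 (solvent and promoter), 85 °C; aq. NaOAc work-up
Reagents that add atoms: none
Why: Friedel–Crafts acylation (through O-acylation and Fries-type shift) of the electron-rich resorcinol; its two free ring positions are equivalent, so one ketone forms, and the acyl group deactivates the ring towards a second acylation.

Step 4
Reactants: 7 (5R,9R)-1-(2,4-dihydroxy-3,6-dimethylphenyl)-5,9,13-trimethyltetradecan-1-one
Product: 8 (5R,9R)-1-{2-hydroxy-3,6-dimethyl-4-[(triisopropylsilyl)oxy]phenyl}-5,9,13-trimethyltetradecan-1-one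
Conditions: TIPSCl, imidazole, DMF, 0 °C to rt
Reagents that add atoms: chlorotriisopropylsilane, CC(C)[Si](Cl)(C(C)C)C(C)C
Why: Silyl ether formation is selective because the 2-hydroxyl is hydrogen-bonded to the ketone and flanked by acyl and methyl, so the bulky silyl chloride takes the free 4-hydroxyl.

Step 5
Reactants: 8 (5R,9R)-1-{2-hydroxy-3,6-dimethyl-4-[(triisopropylsilyl)oxy]phenyl}-5,9,13-trimethyltetradecan-1-one
Product: 9 2,5-dimethyl-3-[(triisopropylsilyl)oxy]-6-[(5R,9R)-5,9,13-trimethyltetradecanoyl]phenyl trifluoromethanesulfonate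
Conditions: Tf2O, pyridine, CH2Cl2, 0 °C
Reagents that add atoms: trifluoromethanesulfonic anhydride, O=S(=O)(OS(=O)(=O)C(F)(F)F)C(F)(F)F
Why: O-Sulfonylation of the remaining phenol turns the oxygen on the future C4a into a leaving group for cross-coupling.

Step 6
Reactants: 9 aryl triflate
Product: 10 (5R,9R)-1-{2-ethenyl-3,6-dimethyl-4-[(triisopropylsilyl)oxy]phenyl}-5,9,13-trimethyltetradecan-1-one
Conditions: Bu3SnCH=CH2, Pd(PPh3)4 (cat.), LiCl, 1,4-dioxane, 100 °C
Reagents that add atoms: tributyl(vinyl)stannane, C=C[Sn](CCCC)(CCCC)CCCC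
Why: Stille coupling (oxidative addition of zerovalent palladium into the C–OTf bond, transmetalation from tin, reductive elimination) under neutral conditions that leave the ketone and the silyl ether alone.

Step 7
Reactants: 10 vinyl aryl ketone
Product: 11 (6R,10R)-2-{2-ethenyl-3,6-dimethyl-4-[(triisopropylsilyl)oxy]phenyl}-6,10,14-trimethylpentadecan-2-ol (both C2 epimers)
Conditions: MeLi, CeCl3 (anhydrous), THF, −78 °C; then 10, −78 to 0 °C; aq. NH4Cl
Reagents that add atoms: methyllithium, [Li]C
Why: 1,2-Addition of an organocerium reagent, which is strongly nucleophilic but weakly basic and so adds to the hindered, enolisable aryl ketone; the new carbinol centre forms as both epimers, which is harmless because it becomes planar in step 9.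

Step 8
Reactants: 11 tertiary benzylic alcohol
Product: 12 (6R,10R)-2-{2-ethenyl-3,6-dimethyl-4-[(triisopropylsilyl)oxy]phenyl}-6,10,14-trimethylpentadecan-2-yl hydroperoxide (both C2 epimers)
Conditions: H2O2 (50 % aq., large excess), H2SO4 (cat.), THF, 0 °C, short reaction time
Reagents that add atoms: hydrogen peroxide, OO
Why: SN1 perhydrolysis, the standard route to cumyl-type hydroperoxides: the tertiary benzylic cation, stabilised by the para silyloxy group, is captured by the excess of H2O2, and dilute acid at 0 °C should keep the hydroperoxide from rearranging.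

Step 9
Reactants: 12 tertiary benzylic hydroperoxide
Product: 15 triisopropyl({(2S)-2,5,8-trimethyl-2-[(4R,8R)-4,8,12-trimethyltridecyl]-2H-chromen-6-yl}oxy)silane, via aryloxy oxocarbenium ion 13 (not isolated), via chroman-4-yl cation 14 (not isolated)
Conditions: confined chiral imidodiphosphorimidate (IDPi) Brønsted acid (5 mol %), 5 Å molecular sieves, CHCl3, −40 °C
Reagents that add atoms: none
Why: Proposed new method: the chiral acid protonates the terminal peroxide oxygen of 12 and the aryl group migrates from C2 to O1 with loss of water (Hock/Criegee 1,2-shift), which makes the O1–C8a bond and gives the aryloxy oxocarbenium ion 13 paired with the chiral anion; C3, the terminal carbon of the ortho vinyl group, then attacks C2 (Prins-type cation–olefin addition) and the benzylic, O1-stabilised C4 cation 14 loses a C3 proton to leave the C3=C4 bond. The closest known reaction types are the interrupted Hock rearrangement of benzylic hydroperoxides, in which the aryloxy oxocarbenium ion is trapped by a π-nucleophile instead of water, and confined chiral Brønsted acid catalysis of additions to oxocarbenium ion pairs derived from methyl alkyl ketones and of olefin cyclisations that form tertiary ethers. The pyran ring closes in a 6-endo-trig mode on the styrene terminus, the only mode that places the charge on the benzylic C4. C2, the only new stereocentre, is controlled by the chiral counteranion, whose narrow pocket must tell the methyl group from the C16 chain on the planar C2=O+ unit and present one face to the tethered vinyl group. The step needs aryl migration in preference to methyl or alkyl migration and to loss of H2O2, which the para silyloxy group on the migrating ring should secure, and it needs hydrolysis of 13 (plain Hock cleavage) to be held back, which the molecular sieves and the intramolecular trap should secure.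

Step 10
Reactants: 15 silyl-protected chromene
Product: 16 (2S)-2,5,8-trimethyl-2-[(4R,8R)-4,8,12-trimethyltridecyl]-2H-chromen-6-ol (target)
Conditions: TBAF, AcOH, THF, 0 °C
Reagents that add atoms: none
Why: Fluoride cleaves the aryl silyl ether through Si–F bond formation, acetic acid buffers the phenoxide so the electron-rich chromenol is not oxidised, and C2 is not involved.

**Compound list**

1 | natural phytol, (2E,7R,11R)-3,7,11,15-tetramethylhexadec-2-en-1-ol | OC/C=C(C)/CCC[C@H](C)CCC[C@H](C)CCCC(C)C | starting material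
2 | secondary ozonide, 3-(hydroxymethyl)-5-methyl-5-[(4R,8R)-4,8,12-trimethyltridecyl]-1,2,4-trioxolane (ring diastereomers) | OCC1OOC(C)(CCC[C@H](C)CCC[C@H](C)CCCC(C)C)O1 | intermediate (not isolated)
3 | phytone, (6R,10R)-6,10,14-trimethylpentadecan-2-one | CC(=O)CCC[C@H](C)CCC[C@H](C)CCCC(C)C | intermediate
4 | (6R,10R)-1,1,1-tribromo-6,10,14-trimethylpentadecan-2-one | BrC(Br)(Br)C(=O)CCC[C@H](C)CCC[C@H](C)CCCC(C)C | intermediate (not isolated)
5 | (5R,9R)-5,9,13-trimethyltetradecanoic acid | OC(=O)CCC[C@H](C)CCC[C@H](C)CCCC(C)C | intermediate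
6 | 2,5-dimethylresorcinol (2,5-dimethylbenzene-1,3-diol) | Cc1cc(O)c(C)c(O)c1 | starting material
7 | (5R,9R)-1-(2,4-dihydroxy-3,6-dimethylphenyl)-5,9,13-trimethyltetradecan-1-one | Cc1cc(O)c(C)c(O)c1C(=O)CCC[C@H](C)CCC[C@H](C)CCCC(C)C | intermediate
8 | (5R,9R)-1-{2-hydroxy-3,6-dimethyl-4-[(triisopropylsilyl)oxy]phenyl}-5,9,13-trimethyltetradecan-1-one | Cc1cc(O[Si](C(C)C)(C(C)C)C(C)C)c(C)c(O)c1C(=O)CCC[C@H](C)CCC[C@H](C)CCCC(C)C | intermediate
9 | 2,5-dimethyl-3-[(triisopropylsilyl)oxy]-6-[(5R,9R)-5,9,13-trimethyltetradecanoyl]phenyl trifluoromethanesulfonate | Cc1cc(O[Si](C(C)C)(C(C)C)C(C)C)c(C)c(OS(=O)(=O)C(F)(F)F)c1C(=O)CCC[C@H](C)CCC[C@H](C)CCCC(C)C | intermediate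
10 | (5R,9R)-1-{2-ethenyl-3,6-dimethyl-4-[(triisopropylsilyl)oxy]phenyl}-5,9,13-trimethyltetradecan-1-one | Cc1cc(O[Si](C(C)C)(C(C)C)C(C)C)c(C)c(C=C)c1C(=O)CCC[C@H](C)CCC[C@H](C)CCCC(C)C | intermediate
11 | (6R,10R)-2-{2-ethenyl-3,6-dimethyl-4-[(triisopropylsilyl)oxy]phenyl}-6,10,14-trimethylpentadecan-2-ol (both C2 epimers) | Cc1cc(O[Si](C(C)C)(C(C)C)C(C)C)c(C)c(C=C)c1C(C)(O)CCC[C@H](C)CCC[C@H](C)CCCC(C)C | intermediate
12 | (6R,10R)-2-{2-ethenyl-3,6-dimethyl-4-[(triisopropylsilyl)oxy]phenyl}-6,10,14-trimethylpentadecan-2-yl hydroperoxide (both C2 epimers) | Cc1cc(O[Si](C(C)C)(C(C)C)C(C)C)c(C)c(C=C)c1C(C)(OO)CCC[C@H](C)CCC[C@H](C)CCCC(C)C | intermediate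
13 | {2-ethenyl-3,6-dimethyl-4-[(triisopropylsilyl)oxy]phenyl}[(6R,10R)-6,10,14-trimethylpentadecan-2-ylidene]oxidanium (aryloxy oxocarbenium ion) | Cc1cc(O[Si](C(C)C)(C(C)C)C(C)C)c(C)c(C=C)c1[O+]=C(C)CCC[C@H](C)CCC[C@H](C)CCCC(C)C | intermediate (not isolated)
14 | 2,5,8-trimethyl-6-[(triisopropylsilyl)oxy]-2-[(4R,8R)-4,8,12-trimethyltridecyl]-3,4-dihydro-2H-chromen-4-ylium, C2 configured as in 15 | Cc1cc(O[Si](C(C)C)(C(C)C)C(C)C)c(C)c2c1O[C@@](C)(CCC[C@H](C)CCC[C@H](C)CCCC(C)C)C[CH+]2 | intermediate (not isolated)
15 | triisopropyl({(2S)-2,5,8-trimethyl-2-[(4R,8R)-4,8,12-trimethyltridecyl]-2H-chromen-6-yl}oxy)silane | Cc1cc(O[Si](C(C)C)(C(C)C)C(C)C)c(C)c2c1O[C@@](C)(CCC[C@H](C)CCC[C@H](C)CCCC(C)C)C=C2 | intermediate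
16 | (2S)-2,5,8-trimethyl-2-[(4R,8R)-4,8,12-trimethyltridecyl]-2H-chromen-6-ol | Cc1cc(O)c(C)c2c1O[C@@](C)(CCC[C@H](C)CCC[C@H](C)CCCC(C)C)C=C2 | target

**Step count and risks**

Total step count: 10. Longest linear sequence: 10 steps (1 to 16; 2,5-dimethylresorcinol 6 joins at step 3).

Steps most likely to fail:

Step 9 (Proposed new method). What may go wrong: poor facial selectivity in the Prins closure, because the counteranion may not tell methyl from the long chain; hydrolysis of the oxocarbenium ion to phenol and ketone outrunning the closure; cationic oligomerisation of the styrene; or acid-induced ionisation of the C2–O1 bond in the product with loss of configuration. Fallback, known reactions only, setting out from hydroperoxide 12 and phytol 1 and coming back at 15: ordinary aqueous Hock cleavage of 12 (H2SO4 cat., acetone/H2O) gives 3,6-dimethyl-4-[(triisopropylsilyl)oxy]-2-vinylphenol F1 and returns phytone. Phytol 1 is converted with methyl chloroformate and pyridine into methyl (2E,7R,11R)-3,7,11,15-tetramethylhexadec-2-en-1-yl carbonate F2. A Tsuji–Trost asymmetric allylic etherification of F1 with F2 (Pd2(dba)3·CHCl3, chiral N,N′-(cyclohexane-1,2-diyl)bis(2-diphenylphosphinobenzamide) ligand, CH2Cl2) should give the branched tertiary aryl ether triisopropyl{[2,5-dimethyl-4-{[(3S,7R,11R)-3,7,11,15-tetramethylhexadec-1-en-3-yl]oxy}-3-vinylphenyl]oxy}silane F3. Its C–O stereocentre is set by the ligand antipode acting on the E olefin. Ring-closing metathesis of F3 with the second-generation Grubbs catalyst (H2IMes)(PCy3)Cl2Ru=CHPh in CH2Cl2 closes C3=C4 and gives 15.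

Step 8. What may go wrong: the tertiary benzylic cation is intercepted by the neighbouring vinyl group (cyclisation to an indene or to a cyclic ether or peroxide), or the hydroperoxide rearranges prematurely under the acid. Fallback, setting out from triflate 9 and coming back at 15 through ion 13: Baeyer–Villiger oxidation of 9 (mCPBA, CF3CO2H cat., CH2Cl2) with migration of the electron-rich aryl group gives 3,6-dimethyl-4-[(triisopropylsilyl)oxy]-2-[(trifluoromethylsulfonyl)oxy]phenyl (5R,9R)-5,9,13-trimethyltetradecanoate F4, which makes the O1–C8a bond without a hydroperoxide. Stille vinylation as in step 6 gives 2-ethenyl-3,6-dimethyl-4-[(triisopropylsilyl)oxy]phenyl (5R,9R)-5,9,13-trimethyltetradecanoate F5. Methylenation of the ester carbonyl with Cp2TiMe2 (toluene, 70 °C) gives the aryl enol ether triisopropyl({2,5-dimethyl-4-{[(6R,10R)-6,10,14-trimethylpentadec-1-en-2-yl]oxy}-3-vinylphenyl}oxy)silane F6. Protonation of F6 by the chiral acid of step 9 generates oxocarbenium ion 13 directly, and the closure to 15 follows as in the route.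

Step 7. What may go wrong: enolisation or no addition at the hindered, doubly ortho-substituted aryl ketone. Fallback, setting out from ketone 10 and coming back at 12: carbonyl methylenation of 10 with Cp2TiMe2 (toluene, 70 °C) gives the 1,1-disubstituted styrene triisopropyl({2,5-dimethyl-4-[(6R,10R)-6,10,14-trimethylpentadec-1-en-2-yl]-3-vinylphenyl}oxy)silane F7. Markovnikov perhydrolysis of F7 (H2O2, H2SO4 cat., THF, 0 °C) passes through the same tertiary benzylic cation and gives hydroperoxide 12, so alcohol 11 is bypassed.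

**Further compounds**

F1 | step 9 | 3,6-dimethyl-4-[(triisopropylsilyl)oxy]-2-vinylphenol | Cc1cc(O[Si](C(C)C)(C(C)C)C(C)C)c(C)c(C=C)c1O
F2 | step 9 | methyl (2E,7R,11R)-3,7,11,15-tetramethylhexadec-2-en-1-yl carbonate | COC(=O)OC/C=C(C)/CCC[C@H](C)CCC[C@H](C)CCCC(C)C
F3 | step 9 | triisopropyl{[2,5-dimethyl-4-{[(3S,7R,11R)-3,7,11,15-tetramethylhexadec-1-en-3-yl]oxy}-3-vinylphenyl]oxy}silane | Cc1cc(O[Si](C(C)C)(C(C)C)C(C)C)c(C)c(C=C)c1O[C@@](C)(CCC[C@H](C)CCC[C@H](C)CCCC(C)C)C=C
F4 | step 8 | 3,6-dimethyl-4-[(triisopropylsilyl)oxy]-2-[(trifluoromethylsulfonyl)oxy]phenyl (5R,9R)-5,9,13-trimethyltetradecanoate | Cc1cc(O[Si](C(C)C)(C(C)C)C(C)C)c(C)c(OS(=O)(=O)C(F)(F)F)c1OC(=O)CCC[C@H](C)CCC[C@H](C)CCCC(C)C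
F5 | step 8 | 2-ethenyl-3,6-dimethyl-4-[(triisopropylsilyl)oxy]phenyl (5R,9R)-5,9,13-trimethyltetradecanoate | Cc1cc(O[Si](C(C)C)(C(C)C)C(C)C)c(C)c(C=C)c1OC(=O)CCC[C@H](C)CCC[C@H](C)CCCC(C)C
F6 | step 8 | triisopropyl({2,5-dimethyl-4-{[(6R,10R)-6,10,14-trimethylpentadec-1-en-2-yl]oxy}-3-vinylphenyl}oxy)silane | Cc1cc(O[Si](C(C)C)(C(C)C)C(C)C)c(C)c(C=C)c1OC(=C)CCC[C@H](C)CCC[C@H](C)CCCC(C)C
F7 | step 7 | triisopropyl({2,5-dimethyl-4-[(6R,10R)-6,10,14-trimethylpentadec-1-en-2-yl]-3-vinylphenyl}oxy)silane | Cc1cc(O[Si](C(C)C)(C(C)C)C(C)C)c(C)c(C=C)c1C(=C)CCC[C@H](C)CCC[C@H](C)CCCC(C)C
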